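3 questions stood before me, and I wanted one decision from them: which of the 6 flasks to charge for product, and, with the time held, what to change in the poorest.

| flask | starting material | reagent | remark | time |
|---|---|---|---|---|
| Sunday's | 0.050 M | 0.017 M | run made earlier |  |
| Thursday's | 0.050 M | 0.061 M | run made earlier |  |
| Monday's | 0.050 M | 0.19 M | run made earlier |  |
| Saturday's | 0.025 M | 0.055 M | run made earlier |  |
| spring | 0.015 M | 0.0300 M |  | 50 min |
| midnight | 0.030 M | 0.200 M |  | 50 min |
| noon | 0.015 M | 0.0200 M |  | 50 min |
| dusk | 0.012 M | 0.150 M |  | 50 min |
| autumn | 0.050 M | 0.0550 M |  | 50 min |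
| summer | 0.015 M | 0.0550 M |  | 50 min |

| run | time / min | product / % |
|---|---|---|
| Sunday's | 2.00 | 6.2 |
| Sunday's | 5.00 | 8.7 |
| Sunday's | 10.0 | 9.1 |
| Sunday's | 25.0 | 9.9 |
| Thursday's | 3.00 | 24.0 |
| Thursday's | 8.00 | 27.6 |
| Thursday's | 15.0 | 29.1 |
| Thursday's | 25.0 | 29.9 |
| Monday's | 3.00 | 52.8 |
| Monday's | 8.00 | 57.0 |
| Monday's | 15.0 | 57.5 |
| Monday's | 25.0 | 58.8 |
| Saturday's | 6.00 | 27.1 |
| Saturday's | 12.0 | 29.5 |
| Saturday's | 20.0 | 30.1 |
| Saturday's | 25.0 | 31.2 |

(readings scatter by 0.5 percentage points)

- the earlier runs were read with a standard deviation of 0.5 percentage points
- a reading or a percentage of product counts all its forms, free or not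

- all flasks from highest to lowest amount of product, in percent of the starting material charged, at 50 min (spring / midnight / noon / dusk / autumn / summer)
- the amount of product, in percent of the starting material charged of the flask you put first, at 50 min
- the amount of product, in percent of the starting material charged of the flask you put last, at 50 min

Every earlier run rose within minutes to a shelf and then crept: Thursday's gained 0.8 percentage points between 15.0 min and 25.0 min. So I reckoned with shelves. Monday's, with ten times the reagent of Sunday's and the same starting material, ended at 58.8% against 9.9%.

I therefore looked for the crossing. Thursday's last reading leaves 0.0461 M of reagent not spent on product, and multiplying this by the ratio of charge not read as product to charge read as product gives 0.108 M. I call this the half-point reagent: the reagent, net of product, at which a shelf holds half the charge as product, a selectivity factor written as a concentration. As readings, Sunday's gives 0.110 M and Monday's 0.113 M. Each flask then follows from one line: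

product share = reagent not spent / (reagent not spent + half-point)

Solving this, I got 62.7% for midnight and 14.2% for noon, whose reagent lies below the half-point. So I would charge midnight, and in noon I would raise the reagent.

The forecast gave midnight > dusk > summer > autumn > spring > noon, with 63.7% first and 14.7% last, both above my figures. Its ground was this: “The product levels off quickly at a value set by the reagent”.

Midnight gave 61.7% and noon 16.2%, in the order midnight > dusk > summer > autumn > spring > noon. Left longer, midnight's product has moved by 5 points at 187 min, so a shelf describes this time and not the end. Midnight's charge was 1.85 half-points and noon's 0.185, and the reckoning stood 1.00 point above midnight and 2 points below noon.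

    starting material ⇌ intermediate A (K = 7.50, k = 0.00620 /s)
    starting material + reagent → product (k = 0.0480 /M/s)
    reagent + intermediate A ⇌ intermediate B (K = 140 /M, k = 0.180 /M/s)
    intermediate A ⇌ intermediate C (K = 2.40, k = 0.0890 /s)
    crystals ⇌ product, rate k5*(cs5 - [product]) while solid is left; crystals form when [product] > cs5 (solubility = 11.0 mM, k = 0.710 /s)

For noon's neighbour with 0.080 M of reagent, the half-point gives 40.6%. The computed flask holds 41.4%.

(The readings were computed for an exercise.)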